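The route rests on disconnecting the C1–H bond of the benzylic carbinol on the 3,4-dimethoxyphenyl ring, so that C1 and its neighbour C2 (carrying the acyloxymethyl and 4-methoxycinnamyl arms) become an aryl ketone and an acidic, freely epimerising methine flanked by a carboxamide. A ruthenium-catalysed asymmetric transfer hydrogenation with dynamic kinetic resolution then converts the racemic 2-cinnamyl β-keto amide into one syn β-hydroxy amide, fixing both stereocentres in a single operation. The precursor is assembled by Claisen acylation and linear Tsuji–Trost allylation; amide reduction, site-selective acylation with a geometrically defined Z acid and desilylation finish the synthesis.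

Key step: step 4

Assumption: TsDPEN denotes N-(p-toluenesulfonyl)-1,2-diphenylethane-1,2-diamine; its (S,S) ruthenium complex is taken to add hydride to the Re face of the aryl ketone as it does with simple aryl alkyl ketones, the sense is to be checked by Mosher ester analysis of the hydroxy amide, and the (R,R) complex would be used if the check showed the opposite sense.

Step 1
Reactants: 1 methyl 3,4-dimethoxybenzoate; 2 N,N-dimethylacetamide
Product: 4 3-(3,4-dimethoxyphenyl)-N,N-dimethyl-3-oxopropanamide, via amide lithium enolate 3 (not isolated)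
Conditions: LiN(i-Pr)2 (2.3 equiv), 2 (2.3 equiv), THF, −78 °C; then 1, −78 → 0 °C; aq NH4Cl
Reagents that add atoms: LiN(i-Pr)2, [Li]N(C(C)C)C(C)C (supplies only the lithium of 3)
Why: Crossed Claisen condensation in which the amide lithium enolate acylates the non-enolisable aryl ester, the extra equivalent of enolate deprotonating the β-keto amide as it forms so that its ketone is shielded from a second addition and the acylation is driven to completion.

Step 2
Reactants: 5 4-methoxybenzaldehyde; 6 vinylmagnesium bromide
Product: 8 rac-1-(4-methoxyphenyl)prop-2-en-1-yl methyl carbonate, via bromomagnesium alkoxide 7 (not isolated)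
Conditions: THF, 0 °C; then ClCO2Me, 0 °C → rt; aq NaHCO3; used promptly
Reagents that add atoms: methyl chloroformate, COC(=O)Cl
Why: Grignard 1,2-addition to the aldehyde followed by O-acylation of the magnesium alkoxide in the same flask avoids handling the acid-labile free carbinol, and the racemic centre is erased at the π-allyl stage of the next step.

Step 3
Reactants: 4 3-(3,4-dimethoxyphenyl)-N,N-dimethyl-3-oxopropanamide; 8 rac-1-(4-methoxyphenyl)prop-2-en-1-yl methyl carbonate
Product: 9 rac-3-(3,4-dimethoxyphenyl)-2-[(E)-3-(4-methoxyphenyl)prop-2-en-1-yl]-N,N-dimethyl-3-oxopropanamide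
Conditions: Pd(PPh3)4 (3 mol %), 4 (1.5 equiv), THF, rt → 40 °C
Reagents that add atoms: none
Why: Tsuji–Trost allylic alkylation in which zerovalent palladium ionises the carbonate to a 1-aryl π-allyl complex of divalent palladium, the expelled methyl carbonate loses CO2 to give the methoxide that deprotonates 4, and the soft enolate attacks the unsubstituted allyl terminus so that the alkene stays conjugated with the anisyl ring as the E isomer, while the excess of 4 suppresses double allylation and the new C2 centre is left racemic and labile on purpose.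

Step 4
Reactants: 9 rac-3-(3,4-dimethoxyphenyl)-2-[(E)-3-(4-methoxyphenyl)prop-2-en-1-yl]-N,N-dimethyl-3-oxopropanamide
Product: 10 (2S,3S)-3-(3,4-dimethoxyphenyl)-3-hydroxy-2-[(E)-3-(4-methoxyphenyl)prop-2-en-1-yl]-N,N-dimethylpropanamide
Conditions: RuCl[(S,S)-TsDPEN](p-cymene) (2 mol %), HCO2H/Et3N (5:2), CH2Cl2, 35 °C
Reagents that add atoms: none
Why: Noyori–Ikariya asymmetric transfer hydrogenation run as a dynamic kinetic resolution: formate turns the 16-electron ruthenium amide into the 18-electron hydride amine complex, which hands its Ru–H hydride and N–H proton to the aryl ketone C=O in an outer-sphere six-membered transition state, while triethylamine interconverts the two C2 epimers of 9 through the enol of the doubly activated methine faster than either is reduced. The closest known reaction type is the transfer hydrogenation of racemic α-alkyl β-keto amides to syn β-hydroxy amides, and no ring is closed. C3 is controlled by the catalyst, since a CH/π contact between the dimethoxyphenyl ring and the p-cymene ligand fixes the ketone so that the (S,S)-diamine complex should add hydride to the Re face and give the 3S carbinol, as with simple aryl alkyl ketones. C2 is controlled by the rate difference between the equilibrating epimers, because only the one that turns its cinnamyl chain away from the incoming Ru–H/N–H pair fits this transition state, which leads to the 2S,3S syn isomer. The step needs ketone face selectivity and syn selectivity, and the substrate secures both by offering an aryl ketone with a single acidic α-hydrogen beside a tertiary amide, a styrene that the formate-derived hydride should not reduce and a product that can no longer epimerise. The electron-rich ketone is expected to react slowly, which is why gentle warming and an extended reaction time are planned.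

Step 5
Reactants: 10 (2S,3S)-3-(3,4-dimethoxyphenyl)-3-hydroxy-2-[(E)-3-(4-methoxyphenyl)prop-2-en-1-yl]-N,N-dimethylpropanamide
Product: 11 (1S,2R)-1-(3,4-dimethoxyphenyl)-2-[(E)-3-(4-methoxyphenyl)prop-2-en-1-yl]propane-1,3-diol
Conditions: LiH2NBH3 (from BH3·NH3 and LiN(i-Pr)2, 4.5 equiv), THF, 0 °C → rt; aq NH4Cl
Reagents that add atoms: none
Why: Amidoborane reduction of a tertiary amide, in which hydride addition, collapse of the hemiaminal with loss of dimethylamine and fast reduction of the resulting aldehyde give the primary alcohol by C–N cleavage, the weakly basic and non-hydroborating reagent being expected to leave the C2 centre, the benzylic alkoxide and the styrene untouched.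

Step 6
Reactants: 12 (E)-crotonaldehyde
Product: 13 (Z)-2-iodobut-2-enal
Conditions: I2, K2CO3, DMAP (0.2 equiv), THF/H2O (1:1), rt
Reagents that add atoms: iodine, II
Why: α-Iodination of an enal by a Morita–Baylis–Hillman-type sequence (conjugate addition of DMAP, iodination of the enolate, E1cB loss of DMAP), which should give the more stable geometry with methyl trans to formyl, that is the Z iodide.

Step 7
Reactants: 13 (Z)-2-iodobut-2-enal
Product: 14 (Z)-2-iodobut-2-en-1-ol
Conditions: NaBH4, CeCl3·7H2O, MeOH, 0 °C
Reagents that add atoms: none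
Why: Luche 1,2-reduction of the enal carbonyl, in which the cerium-activated borohydride does not add in conjugate fashion and leaves the vinyl iodide and its geometry intact.

Step 8
Reactants: 14 (Z)-2-iodobut-2-en-1-ol
Product: 15 (Z)-tert-butyl[(2-iodobut-2-en-1-yl)oxy]dimethylsilane
Conditions: TBSCl, imidazole, CH2Cl2, 0 °C → rt
Reagents that add atoms: tert-butyldimethylsilyl chloride, CC(C)(C)[Si](C)(C)Cl
Why: Standard imidazole-promoted silylation of a primary allylic alcohol, which masks the hydroxyl during metalation and acyl activation.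

Step 9
Reactants: 15 (Z)-tert-butyl[(2-iodobut-2-en-1-yl)oxy]dimethylsilane
Product: 17 (Z)-2-{[(tert-butyldimethylsilyl)oxy]methyl}but-2-enoic acid, via vinyllithium 16 (not isolated)
Conditions: t-BuLi (2.1 equiv), Et2O, −78 °C; CO2 (g), −78 → 0 °C; cold 0.5 M HCl to pH 4
Reagents that add atoms: carbon dioxide, O=C=O; tert-butyllithium, [Li]C(C)(C)C (supplies only the lithium of 16)
Why: Iodine–lithium exchange of a vinyl iodide at −78 °C gives a configurationally stable vinyllithium whose carboxylation with CO2 retains the alkene geometry, diethyl ether and the low temperature holding back a 1,3 oxygen-to-carbon silyl shift and loss of silanolate.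

Step 10
Reactants: 11 (1S,2R)-1-(3,4-dimethoxyphenyl)-2-[(E)-3-(4-methoxyphenyl)prop-2-en-1-yl]propane-1,3-diol; 17 (Z)-2-{[(tert-butyldimethylsilyl)oxy]methyl}but-2-enoic acid
Product: 19 (2R,3S)-3-(3,4-dimethoxyphenyl)-3-hydroxy-2-[(E)-3-(4-methoxyphenyl)prop-2-en-1-yl]propyl (Z)-2-{[(tert-butyldimethylsilyl)oxy]methyl}but-2-enoate, via mixed anhydride 18 (not isolated)
Conditions: 17 (1.05 equiv), 2,4,6-Cl3C6H2COCl, Et3N, toluene, 0 °C; then 11, DMAP, −20 → 0 °C
Reagents that add atoms: 2,4,6-trichlorobenzoyl chloride, O=C(Cl)c1c(Cl)cc(Cl)cc1Cl (supplies only the aroyl group of 18)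
Why: Yamaguchi esterification, in which DMAP opens the mixed anhydride at the less hindered enoyl carbonyl and the acylpyridinium is captured by the unhindered primary hydroxyl much faster than by the secondary benzylic one, the low temperature and near-stoichiometric acid limiting Z to E isomerisation by reversible conjugate addition.

Step 11
Reactants: 19 (2R,3S)-3-(3,4-dimethoxyphenyl)-3-hydroxy-2-[(E)-3-(4-methoxyphenyl)prop-2-en-1-yl]propyl (Z)-2-{[(tert-butyldimethylsilyl)oxy]methyl}but-2-enoate
Product: 20 (2R,3S)-3-(3,4-dimethoxyphenyl)-3-hydroxy-2-[(E)-3-(4-methoxyphenyl)prop-2-en-1-yl]propyl (Z)-2-(hydroxymethyl)but-2-enoate (target CNP0280662.1)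
Conditions: Bu4NF, AcOH (1:1), THF, 0 °C → rt
Reagents that add atoms: none
Why: Fluoride-mediated cleavage of the primary allylic silyl ether, with acetic acid buffering the liberated alkoxide so that neither a 1,3-acyl shift to the benzylic hydroxyl nor isomerisation of the Z enoate should occur.

Compound list
1 | methyl 3,4-dimethoxybenzoate | COC(=O)c1ccc(OC)c(OC)c1 | starting material
2 | N,N-dimethylacetamide | CC(=O)N(C)C | starting material
3 | lithium 1-(dimethylamino)ethen-1-olate (lithium enolate of 2) | C=C(O[Li])N(C)C | intermediate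
4 | 3-(3,4-dimethoxyphenyl)-N,N-dimethyl-3-oxopropanamide | CN(C)C(=O)CC(=O)c1ccc(OC)c(OC)c1 | intermediate
5 | 4-methoxybenzaldehyde | COc1ccc(C=O)cc1 | starting material
6 | vinylmagnesium bromide | C=C[Mg]Br | starting material
7 | bromomagnesium 1-(4-methoxyphenyl)prop-2-en-1-olate (racemic) | C=CC(O[Mg]Br)c1ccc(OC)cc1 | intermediate
8 | rac-1-(4-methoxyphenyl)prop-2-en-1-yl methyl carbonate | COC(=O)OC(C=C)c1ccc(OC)cc1 | intermediate
9 | rac-3-(3,4-dimethoxyphenyl)-2-[(E)-3-(4-methoxyphenyl)prop-2-en-1-yl]-N,N-dimethyl-3-oxopropanamide | CN(C)C(=O)C(C/C=C/c1ccc(OC)cc1)C(=O)c1ccc(OC)c(OC)c1 | intermediate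
10 | (2S,3S)-3-(3,4-dimethoxyphenyl)-3-hydroxy-2-[(E)-3-(4-methoxyphenyl)prop-2-en-1-yl]-N,N-dimethylpropanamide (syn) | CN(C)C(=O)[C@@H](C/C=C/c1ccc(OC)cc1)[C@H](O)c1ccc(OC)c(OC)c1 | intermediate
11 | (1S,2R)-1-(3,4-dimethoxyphenyl)-2-[(E)-3-(4-methoxyphenyl)prop-2-en-1-yl]propane-1,3-diol | OC[C@@H](C/C=C/c1ccc(OC)cc1)[C@H](O)c1ccc(OC)c(OC)c1 | intermediate
12 | (E)-crotonaldehyde | C/C=C/C=O | starting material
13 | (Z)-2-iodobut-2-enal (methyl cis to iodine) | C/C=C(/C=O)I | intermediate
14 | (Z)-2-iodobut-2-en-1-ol | C/C=C(/CO)I | intermediate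
15 | (Z)-tert-butyl[(2-iodobut-2-en-1-yl)oxy]dimethylsilane | C/C=C(/CO[Si](C)(C)C(C)(C)C)I | intermediate
16 | [1-(tert-butyldimethylsilyloxy)but-2-en-2-yl]lithium (methyl cis to lithium) | C/C=C(/CO[Si](C)(C)C(C)(C)C)[Li] | intermediate
17 | (Z)-2-{[(tert-butyldimethylsilyl)oxy]methyl}but-2-enoic acid (methyl cis to carboxyl) | C/C=C(/CO[Si](C)(C)C(C)(C)C)C(=O)O | intermediate
18 | (Z)-2-{[(tert-butyldimethylsilyl)oxy]methyl}but-2-enoic 2,4,6-trichlorobenzoic anhydride | C/C=C(/CO[Si](C)(C)C(C)(C)C)C(=O)OC(=O)c1c(Cl)cc(Cl)cc1Cl | intermediate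
19 | (2R,3S)-3-(3,4-dimethoxyphenyl)-3-hydroxy-2-[(E)-3-(4-methoxyphenyl)prop-2-en-1-yl]propyl (Z)-2-{[(tert-butyldimethylsilyl)oxy]methyl}but-2-enoate | C/C=C(/CO[Si](C)(C)C(C)(C)C)C(=O)OC[C@@H](C/C=C/c1ccc(OC)cc1)[C@H](O)c1ccc(OC)c(OC)c1 | intermediate
20 | (2R,3S)-3-(3,4-dimethoxyphenyl)-3-hydroxy-2-[(E)-3-(4-methoxyphenyl)prop-2-en-1-yl]propyl (Z)-2-(hydroxymethyl)but-2-enoate | C/C=C(/CO)C(=O)OC[C@@H](C/C=C/c1ccc(OC)cc1)[C@H](O)c1ccc(OC)c(OC)c1 | target

Total step count: 11 steps.
Longest linear sequence: 6 steps (steps 1, 3, 4, 5, 10 and 11; the acid branch, steps 6 to 11, is equally long).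

Steps most likely to fail

Step 4. The electron-rich ketone may be reduced too slowly, the syn preference between the equilibrating epimers may be poor, or hydride may add to the unexpected face. The fallback is an auxiliary-controlled aldol route that sets out from 5 and 6 and comes back at 11. Addition of 6 to 5 with aqueous NH4Cl work-up would give rac-1-(4-methoxyphenyl)prop-2-en-1-ol F1. Johnson–Claisen rearrangement with triethyl orthoacetate and catalytic propionic acid at 140 °C would give ethyl (E)-5-(4-methoxyphenyl)pent-4-enoate F2. LiOH in THF/H2O would give (E)-5-(4-methoxyphenyl)pent-4-enoic acid F3. Pivaloyl chloride and Et3N, then (S)-4-benzyloxazolidin-2-one with LiCl, would give (S)-4-benzyl-3-[(E)-5-(4-methoxyphenyl)pent-4-enoyl]oxazolidin-2-one F4. Bu2BOTf and i-Pr2NEt in CH2Cl2, then commercial 3,4-dimethoxybenzaldehyde at −78 → 0 °C, should give the Evans syn aldol adduct (4S)-4-benzyl-3-[(2S,3S)-3-(3,4-dimethoxyphenyl)-3-hydroxy-2-[(E)-3-(4-methoxyphenyl)prop-2-en-1-yl]propanoyl]oxazolidin-2-one F5 through the Zimmerman–Traxler chair of the Z boron enolate. LiBH4 in THF/MeOH at 0 °C would remove the auxiliary reductively and deliver diol 11.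

Step 5. The lithium alkoxide of the β-hydroxy amide may undergo retro-aldol cleavage or C2 epimerisation under the basic hydride, or the reduction may stall. The fallback is a stepwise reduction through the aldehyde on a protected carbinol, setting out from 10 and coming back at 11. TESOTf and 2,6-lutidine would give (2S,3S)-3-(3,4-dimethoxyphenyl)-2-[(E)-3-(4-methoxyphenyl)prop-2-en-1-yl]-N,N-dimethyl-3-(triethylsilyloxy)propanamide F6. Cp2Zr(H)Cl in THF at rt should reduce the tertiary amide chemoselectively to (2S,3S)-3-(3,4-dimethoxyphenyl)-2-[(E)-3-(4-methoxyphenyl)prop-2-en-1-yl]-3-(triethylsilyloxy)propanal F7. NaBH4 in MeOH at 0 °C would give (2R,3S)-3-(3,4-dimethoxyphenyl)-2-[(E)-3-(4-methoxyphenyl)prop-2-en-1-yl]-3-(triethylsilyloxy)propan-1-ol F8. Bu4NF buffered with AcOH would then release diol 11.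

Step 10. The activated enoate may isomerise from Z to E, or acylation may spill over to the benzylic hydroxyl. The fallback activates the alcohol instead of the acid, setting out from 11 and 17 and coming back at 19. It is a Mitsunobu esterification (PPh3, diisopropyl azodicarboxylate, THF, 0 °C) in which the carboxylate of 17 displaces the oxyphosphonium group formed at the unhindered primary hydroxyl. No acylating species is generated, so the enoate geometry is not put at risk, and no new compound is made on the way.

Further compounds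
F1 | step 4 | rac-1-(4-methoxyphenyl)prop-2-en-1-ol | C=CC(O)c1ccc(OC)cc1
F2 | step 4 | ethyl (E)-5-(4-methoxyphenyl)pent-4-enoate | CCOC(=O)CC/C=C/c1ccc(OC)cc1
F3 | step 4 | (E)-5-(4-methoxyphenyl)pent-4-enoic acid | OC(=O)CC/C=C/c1ccc(OC)cc1
F4 | step 4 | (S)-4-benzyl-3-[(E)-5-(4-methoxyphenyl)pent-4-enoyl]oxazolidin-2-one | O=C1OC[C@H](Cc2ccccc2)N1C(=O)CC/C=C/c1ccc(OC)cc1
F5 | step 4 | (4S)-4-benzyl-3-[(2S,3S)-3-(3,4-dimethoxyphenyl)-3-hydroxy-2-[(E)-3-(4-methoxyphenyl)prop-2-en-1-yl]propanoyl]oxazolidin-2-one | O=C1OC[C@H](Cc2ccccc2)N1C(=O)[C@@H](C/C=C/c1ccc(OC)cc1)[C@H](O)c1ccc(OC)c(OC)c1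
F6 | step 5 | (2S,3S)-3-(3,4-dimethoxyphenyl)-2-[(E)-3-(4-methoxyphenyl)prop-2-en-1-yl]-N,N-dimethyl-3-(triethylsilyloxy)propanamide | CN(C)C(=O)[C@@H](C/C=C/c1ccc(OC)cc1)[C@H](O[Si](CC)(CC)CC)c1ccc(OC)c(OC)c1
F7 | step 5 | (2S,3S)-3-(3,4-dimethoxyphenyl)-2-[(E)-3-(4-methoxyphenyl)prop-2-en-1-yl]-3-(triethylsilyloxy)propanal | O=C[C@@H](C/C=C/c1ccc(OC)cc1)[C@H](O[Si](CC)(CC)CC)c1ccc(OC)c(OC)c1
F8 | step 5 | (2R,3S)-3-(3,4-dimethoxyphenyl)-2-[(E)-3-(4-methoxyphenyl)prop-2-en-1-yl]-3-(triethylsilyloxy)propan-1-ol | OC[C@@H](C/C=C/c1ccc(OC)cc1)[C@H](O[Si](CC)(CC)CC)c1ccc(OC)c(OC)c1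
F0 | step 10 | none | none
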